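**Strategy.** The saturated ring is disconnected at C1–C8a (tetralin numbering: C1 carries the side chain, C4 the methyl; C11 is the side-chain carbon on C1, C20 its CH2O carbon). Two features are exploited: C8a lies para to the C6 oxygen, and C20 stands 1,3 to C1 and can be a carboxyl. C20 and C1 are therefore tied in a temporary cis-β-lactone, made by a catalytic asymmetric ketene–aldehyde cycloaddition that joins the two chiral halves. In the key step the arene displaces the lactone oxygen at C1 with inversion: this closes the carbocycle, turns the C1–O centre into the C1–aryl centre beside the preset C11, and frees C20 as the acid.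

Key step: step 8

Assumption: in steps 2 and 7 the ligand enantiomer and the cinchona pseudoenantiomer written are those expected by analogy to give the drawn configuration; the mirror-image ligand and O-TMS-quinine are equally available if the sense proves opposite.

Step 1
Reactants: 1 2,3-dimethoxybenzaldehyde
Product: 2 2,3-dimethoxystyrene
Conditions: Ph3PCH3Br, KOtBu, THF, 0 °C → rt
Reagents that add atoms: methyltriphenylphosphonium bromide, C[P+](c1ccccc1)(c1ccccc1)c1ccccc1.[Br-]
Why: Wittig methylenation of an aromatic aldehyde with the non-stabilised ylide is dependable and creates no stereocentre.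

Step 2
Reactants: 2 2,3-dimethoxystyrene
Product: 3 (R)-3-(2,3-dimethoxyphenyl)but-1-ene
Conditions: [(allyl)NiBr]2 (cat.), (Sa,Rc,Rc)-binaphthol/bis(1-phenylethyl)amine phosphoramidite (cat.), NaBArF4, ethylene (1 atm), CH2Cl2, −78 °C
Reagents that add atoms: ethylene, C=C
Why: Nickel-catalysed asymmetric hydrovinylation (RajanBabu type): a cationic Ni–H adds to the styrene to give an η3-benzyl nickel species, ethylene inserts and β-hydride elimination releases the 3-arylbutene, the phosphoramidite choosing the alkene face and so setting C4 as (R), while the low temperature holds back isomerisation to the conjugated alkene.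

Step 3
Reactants: 3 (R)-3-(2,3-dimethoxyphenyl)but-1-ene
Product: 4 (R)-4-(2,3-dimethoxyphenyl)pentanal
Conditions: Rh(acac)(CO)2 (cat.), Xantphos, CO/H2 (1:1, 10 bar), toluene, 60 °C
Reagents that add atoms: carbon monoxide, [C-]#[O+]
Why: Linear-selective rhodium hydroformylation with a wide-bite-angle diphosphine; the α-branch further disfavours the branched alkyl-rhodium, so the allylic stereocentre should not be reached by β-hydride elimination.

Step 4
Reactants: 5 (S)-3-bromo-2-methylpropan-1-ol
Product: 6 (S)-3-bromo-2-methylpropyl acetate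
Conditions: Ac2O, pyridine, DMAP (cat.), CH2Cl2, 0 °C → rt
Reagents that add atoms: acetic anhydride, CC(=O)OC(C)=O
Why: DMAP-catalysed acetylation; the acetate masks the alcohol in a form that tolerates the organozinc, the acid chloride and the Lewis acid, and it is shed without an extra step in the hydride reduction of step 9.

Step 5
Reactants: 6 (S)-3-bromo-2-methylpropyl acetate; 7 tert-butyl 4-bromobutanoate
Product: 9 tert-butyl (R)-7-acetoxy-6-methylheptanoate, via alkylzinc bromide 8 (not isolated)
Conditions: Zn dust (BrCH2CH2Br/TMSCl-activated), LiCl, THF, 50 °C; then 7, Pd2(dba)3 (cat.), PCyp3 (cat.), N-methylimidazole, THF/NMP, 80 °C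
Reagents that add atoms: none
Why: LiCl-promoted zinc insertion (Knochel) followed by a Pd/trialkylphosphine alkyl–alkyl Negishi coupling (Fu type) with an unbranched primary bromide; the purchased stereocentre is β to the metal and takes no part, so it becomes C15 unchanged.

Step 6
Reactants: 9 tert-butyl (R)-7-acetoxy-6-methylheptanoate
Product: 11 (R)-7-acetoxy-6-methylheptanoyl chloride, via free carboxylic acid 10 (not isolated)
Conditions: SOCl2 (excess, trace HCl), rt; evaporate
Reagents that add atoms: thionyl chloride, O=S(Cl)Cl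
Why: Direct conversion of a tert-butyl ester into the acid chloride with thionyl chloride (HCl-mediated loss of tert-butyl chloride, then chlorination of the acid), a reaction to which primary alkyl esters such as the acetate are inert.

Step 7
Reactants: 4 (R)-4-(2,3-dimethoxyphenyl)pentanal; 11 (R)-7-acetoxy-6-methylheptanoyl chloride
Product: 13 (3S,4R)-3-[(R)-5-acetoxy-4-methylpentyl]-4-[(R)-3-(2,3-dimethoxyphenyl)butyl]oxetan-2-one, via ketene 12 (not isolated)
Conditions: O-TMS-quinidine (10 mol %), LiClO4, iPr2NEt, CH2Cl2/Et2O, −78 °C, slow addition of 11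
Reagents that add atoms: none
Why: Catalytic asymmetric acyl halide–aldehyde cyclocondensation (Nelson variant of the Wynberg ketene–aldehyde [2+2]): the alkaloid adds to the ketene, the ammonium enolate adds to the lithium-activated aldehyde through a closed transition state and lactonises to the cis-3,4-disubstituted β-lactone, the catalyst setting C11 (S) and the C1–O centre (R) together while the remote C4 and C15 centres stand by.

Step 8
Reactants: 13 (3S,4R)-3-[(R)-5-acetoxy-4-methylpentyl]-4-[(R)-3-(2,3-dimethoxyphenyl)butyl]oxetan-2-one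
Product: 14 (2S,6R)-7-acetoxy-2-[(1S,4R)-5,6-dimethoxy-4-methyl-1,2,3,4-tetrahydronaphthalen-1-yl]-6-methylheptanoic acid
Conditions: BF3·OEt2 (3 equiv), CH2Cl2 (high dilution), −78 → −20 °C; aqueous work-up
Reagents that add atoms: none
Why: BF3 binds the lactone carbonyl, and the ring carbon para to the unhindered methoxy group (future C8a) attacks the oxetanone C4 (future C1) from the side opposite the C–O bond; rearomatisation leaves the free C20 acid. The closest known reaction types are the Friedel–Crafts alkylation of arenes by β-lactones through alkyl–oxygen cleavage and the stereospecific Lewis-acid epoxy-arene cyclisation. The six-membered carbocycle closes in a 6-exo-tet mode, and the regiochemistry is forced because the only free position ortho to the tether is the one para to OMe. C1 is set as (S) by inversion of the C–O centre installed in step 7; C11 is not touched and C4 is a spectator, so the cis-lactone maps onto the (1S,11S) pair and the 1,4-trans ring. The step needs substitution to outrun ionisation at C1 (hydride shift, elimination, decarboxylation). This is secured by the β-carboxyl group, which destabilises the secondary cation, by the activated arene held four carbons away, and by the non-nucleophilic counter-ion and low temperature.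

Step 9
Reactants: 14 (2S,6R)-7-acetoxy-2-[(1S,4R)-5,6-dimethoxy-4-methyl-1,2,3,4-tetrahydronaphthalen-1-yl]-6-methylheptanoic acid
Product: 15 (2S,6R)-2-[(1S,4R)-5,6-dimethoxy-4-methyl-1,2,3,4-tetrahydronaphthalen-1-yl]-6-methylheptane-1,7-diol
Conditions: LiAlH4, THF, 0 → 50 °C; Fieser work-up
Reagents that add atoms: none
Why: Hydride reduction takes the carboxylic acid to the C20 alcohol and cleaves the C16 acetate in the same operation; the acid reacts as its carboxylate, so C11 should not epimerise.

Step 10
Reactants: 15 (2S,6R)-2-[(1S,4R)-5,6-dimethoxy-4-methyl-1,2,3,4-tetrahydronaphthalen-1-yl]-6-methylheptane-1,7-diol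
Product: 17 (5R,8S)-8-[(2S,6R)-1,7-dihydroxy-6-methylheptan-2-yl]-3,4-dimethoxy-5-methyl-5,6,7,8-tetrahydronaphthalene-2-carboxylic acid, via trilithiated aryllithium 16 (not isolated)
Conditions: n-BuLi (4.5 equiv), TMEDA, THF, −20 → 0 °C; CO2, −78 °C → rt; 1 M HCl
Reagents that add atoms: carbon dioxide, O=C=O
Why: Directed ortho-metalation: once both alcohols are deprotonated, the base lithiates the only ring C–H ortho to a methoxy group (C7) and CO2 traps the aryllithium; C8–H has no directing neighbour and the tertiary benzylic C–H bonds are too weakly acidic to compete.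

Step 11
Reactants: 17 (5R,8S)-8-[(2S,6R)-1,7-dihydroxy-6-methylheptan-2-yl]-3,4-dimethoxy-5-methyl-5,6,7,8-tetrahydronaphthalene-2-carboxylic acid
Product: 19 (5R,8S)-8-[(2S,6R)-1,7-diacetoxy-6-methylheptan-2-yl]-3,4-dimethoxy-5-methyl-5,6,7,8-tetrahydronaphthalene-2-carboxylic acid, via mixed acetic anhydride 18 (not isolated)
Conditions: Ac2O, pyridine, DMAP (cat.), CH2Cl2, rt; then H2O/THF, rt
Reagents that add atoms: acetic anhydride, CC(=O)OC(C)=O
Why: DMAP-catalysed acetylation of the two primary alcohols; the aryl acid is carried for a time as its mixed anhydride, which water cleaves back to the acid in the work-up.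

Step 12
Reactants: 19 (5R,8S)-8-[(2S,6R)-1,7-diacetoxy-6-methylheptan-2-yl]-3,4-dimethoxy-5-methyl-5,6,7,8-tetrahydronaphthalene-2-carboxylic acid
Product: 20 (5R,8S)-8-[(2S,6R)-1,7-diacetoxy-6-methylheptan-2-yl]-3,4-dihydroxy-5-methyl-5,6,7,8-tetrahydronaphthalene-2-carboxylic acid
Conditions: BBr3 (5 equiv), CH2Cl2, −78 → −20 °C; ice-water
Reagents that add atoms: none
Why: Lewis-acid cleavage of aryl methyl ethers: the methoxy group ortho to the carboxyl is cleaved through a chelate and the flanked, twisted C5 methoxy group through the resulting cyclic borate, whereas primary acetates should react only at higher temperature.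

**Compound list**

1 | 2,3-dimethoxybenzaldehyde | COc1cccc(C=O)c1OC | starting material
2 | 2,3-dimethoxystyrene | COc1cccc(C=C)c1OC | intermediate
3 | (R)-3-(2,3-dimethoxyphenyl)but-1-ene | C=C[C@@H](C)c1cccc(OC)c1OC | intermediate
4 | (R)-4-(2,3-dimethoxyphenyl)pentanal | O=CCC[C@@H](C)c1cccc(OC)c1OC | intermediate
5 | (S)-3-bromo-2-methylpropan-1-ol | OC[C@H](C)CBr | starting material
6 | (S)-3-bromo-2-methylpropyl acetate | CC(=O)OC[C@H](C)CBr | intermediate
7 | tert-butyl 4-bromobutanoate | CC(C)(C)OC(=O)CCCBr | starting material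
8 | alkylzinc bromide: (S)-(3-acetoxy-2-methylpropyl)zinc bromide (not isolated) | CC(=O)OC[C@H](C)C[Zn]Br | intermediate
9 | tert-butyl (R)-7-acetoxy-6-methylheptanoate | CC(=O)OC[C@H](C)CCCCC(=O)OC(C)(C)C | intermediate
10 | free carboxylic acid: (R)-7-acetoxy-6-methylheptanoic acid (not isolated) | CC(=O)OC[C@H](C)CCCCC(=O)O | intermediate
11 | (R)-7-acetoxy-6-methylheptanoyl chloride | CC(=O)OC[C@H](C)CCCCC(=O)Cl | intermediate
12 | ketene: (R)-2-methyl-7-oxohept-6-en-1-yl acetate (not isolated) | CC(=O)OC[C@H](C)CCCC=C=O | intermediate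
13 | (3S,4R)-3-[(R)-5-acetoxy-4-methylpentyl]-4-[(R)-3-(2,3-dimethoxyphenyl)butyl]oxetan-2-one (cis-β-lactone) | CC(=O)OC[C@H](C)CCC[C@@H]1C(=O)O[C@@H]1CC[C@@H](C)c2cccc(OC)c2OC | intermediate
14 | (2S,6R)-7-acetoxy-2-[(1S,4R)-5,6-dimethoxy-4-methyl-1,2,3,4-tetrahydronaphthalen-1-yl]-6-methylheptanoic acid | CC(=O)OC[C@H](C)CCC[C@H](C(=O)O)[C@@H]1CC[C@@H](C)c2c1ccc(OC)c2OC | intermediate
15 | (2S,6R)-2-[(1S,4R)-5,6-dimethoxy-4-methyl-1,2,3,4-tetrahydronaphthalen-1-yl]-6-methylheptane-1,7-diol | OC[C@H](C)CCC[C@H](CO)[C@@H]1CC[C@@H](C)c2c1ccc(OC)c2OC | intermediate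
16 | trilithiated aryllithium: dilithium dialkoxide of 15 lithiated at C7 (not isolated) | [Li]OC[C@H](C)CCC[C@H](CO[Li])[C@@H]1CC[C@@H](C)c2c1cc([Li])c(OC)c2OC | intermediate
17 | (5R,8S)-8-[(2S,6R)-1,7-dihydroxy-6-methylheptan-2-yl]-3,4-dimethoxy-5-methyl-5,6,7,8-tetrahydronaphthalene-2-carboxylic acid | OC[C@H](C)CCC[C@H](CO)[C@@H]1CC[C@@H](C)c2c1cc(C(=O)O)c(OC)c2OC | intermediate
18 | mixed acetic anhydride of 19 (not isolated) | CC(=O)OC[C@H](C)CCC[C@H](COC(C)=O)[C@@H]1CC[C@@H](C)c2c1cc(C(=O)OC(C)=O)c(OC)c2OC | intermediate
19 | (5R,8S)-8-[(2S,6R)-1,7-diacetoxy-6-methylheptan-2-yl]-3,4-dimethoxy-5-methyl-5,6,7,8-tetrahydronaphthalene-2-carboxylic acid | CC(=O)OC[C@H](C)CCC[C@H](COC(C)=O)[C@@H]1CC[C@@H](C)c2c1cc(C(=O)O)c(OC)c2OC | intermediate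
20 | (5R,8S)-8-[(2S,6R)-1,7-diacetoxy-6-methylheptan-2-yl]-3,4-dihydroxy-5-methyl-5,6,7,8-tetrahydronaphthalene-2-carboxylic acid | CC(=O)OC[C@H](C)CCC[C@H](COC(C)=O)[C@@H]1CC[C@@H](C)c2c1cc(C(=O)O)c(O)c2O | target

**Step count.** 12 steps in total. The longest linear sequence is 9 steps (steps 4–12 from 5; the branch from 1, steps 1–3 and 7–12, is equally long).

**Steps most likely to fail**

Step 8 (ring closure). The risk is ionisation at C1 before the C–C bond forms, which would scramble C1 and open hydride-shift, elimination or decarboxylation channels. The fallback makes the arene the metal nucleophile, so that no cation can arise. It sets out from 13. Iodination (NIS, cat. TFA, MeCN, 0 °C) at the ring carbon para to the unhindered methoxy group should give the iodo-lactone F1. Iodine–magnesium exchange (iPrMgCl·LiCl, THF, −40 °C) gives the arylmagnesium chloride F2, which is not isolated. CuBr·SMe2 (cat.) and TMSCl then bring about the copper-mediated SN2 opening of the β-lactone at C1 with inversion (the known Grignard/copper alkylation of β-lactones, here within one molecule). Acidic work-up returns to the route at 14.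

Step 7 (cyclocondensation). The risk is homodimerisation of the long-chain ketene outrunning the cross [2+2], or erosion of the cis selectivity. The fallback is an auxiliary-controlled aldol route that sets out from 11 and 4. Acid chloride 11 acylates lithiated (S)-4-benzyloxazolidin-2-one (n-BuLi, THF, −78 °C) to give the imide F3. Boron enolisation (Bu2BOTf, iPr2NEt, CH2Cl2, −78 °C) and addition of aldehyde 4 should give the Evans syn-aldol adduct F4. LiOH/H2O2 (THF/H2O, 0 °C) frees the syn-β-hydroxy acid F5. Carboxyl activation (PhSO2Cl, pyridine, 0 °C), which retains the carbinol configuration, closes the cis-β-lactone and returns to the route at 13.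

Step 12 (demethylation). The risk is competing cleavage of the two primary acetates by BBr3 while the ethers are being cleaved. The fallback reverses the order and sets out from 17. BBr3 (CH2Cl2, −78 → 0 °C) on the diol acid gives the catechol diol acid F6. Lipase-catalysed transesterification (CAL-B, vinyl acetate, MTBE, 30 °C), which acylates aliphatic primary alcohols and leaves phenols and the acid alone, then gives 20 directly.

**Further compounds**

F1 | step 8 | (3S,4R)-3-[(R)-5-acetoxy-4-methylpentyl]-4-[(R)-3-(6-iodo-2,3-dimethoxyphenyl)butyl]oxetan-2-one | CC(=O)OC[C@H](C)CCC[C@@H]1C(=O)O[C@@H]1CC[C@@H](C)c2c(I)ccc(OC)c2OC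
F2 | step 8 | arylmagnesium chloride from F1 (magnesium in place of iodine) | CC(=O)OC[C@H](C)CCC[C@@H]1C(=O)O[C@@H]1CC[C@@H](C)c2c([Mg]Cl)ccc(OC)c2OC
F3 | step 7 | (S)-4-benzyl-3-[(R)-7-acetoxy-6-methylheptanoyl]oxazolidin-2-one | CC(=O)OC[C@H](C)CCCCC(=O)N1[C@@H](Cc2ccccc2)COC1=O
F4 | step 7 | (S)-3-{(2S,3R,6R)-2-[(R)-5-acetoxy-4-methylpentyl]-6-(2,3-dimethoxyphenyl)-3-hydroxyheptanoyl}-4-benzyloxazolidin-2-one | CC(=O)OC[C@H](C)CCC[C@@H]([C@H](O)CC[C@@H](C)c1cccc(OC)c1OC)C(=O)N1[C@@H](Cc2ccccc2)COC1=O
F5 | step 7 | (2S,3R,6R)-2-[(R)-5-acetoxy-4-methylpentyl]-6-(2,3-dimethoxyphenyl)-3-hydroxyheptanoic acid | CC(=O)OC[C@H](C)CCC[C@@H]([C@H](O)CC[C@@H](C)c1cccc(OC)c1OC)C(=O)O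
F6 | step 12 | (5R,8S)-8-[(2S,6R)-1,7-dihydroxy-6-methylheptan-2-yl]-3,4-dihydroxy-5-methyl-5,6,7,8-tetrahydronaphthalene-2-carboxylic acid | OC[C@H](C)CCC[C@H](CO)[C@@H]1CC[C@@H](C)c2c1cc(C(=O)O)c(O)c2O
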